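## Analysis of the target

The target 31 is a ten-membered carbocycle (C1–C10, germacrane numbering) fused across C6–C7 to a butenolide (O6–C12(=O)–C11=C7). It carries a ketone at C1, an oxirane on C4–C5, an acetoxymethyl group (C13) on C11, a tiglate on O8 and methyl groups on C4 and C10. The five stereocentres are 4R,5S,6S,8S,10R. The oxirane is cis with respect to the ring (C3 and C6 on the same side, so it is the oxide of a 4Z alkene) and anti (erythro) to the lactone oxygen on C6. O6 and O8 are 1,3-syn, and in a flat drawing the oxirane oxygen, O6, O8 and the C10 methyl all lie on one face. The sensitive sites are: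
- the oxirane beside the lactone carbinol (acid, and transannular attack from C1/C10);
- the butenolide γ-hydrogens at C6 and C8 (base epimerises C6 or expels the C8 acyloxy group);
- C10, α to the ketone;
- two different esters that survive neither enolate nor hydride chemistry.

The synthesis is hard because a medium ring must be closed, the tetrasubstituted C7=C11 alkene must be placed unambiguously, and C8 and C10 must be related to the C4–C6 triad across a flexible ring. The strategy rests on one feature: C1 and C4 are joined by the C2–C3 bridge, and each is bonded to one end of the six-carbon arc C5–C10, which carries oxygen at C6 and C8 and a methyl at C10. Cutting C4–C5 and C1–C10 gives a cyclobutene (C1–C4) and a 3-methylcyclohexenone (C5–C10, C6=O). A [2+2] union followed by cleavage of C1–C4 and C5–C10 gives the ten-membered ring with C1 as an enol ether and C4=C5–C6=O as an enone.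

## Retrosynthetic reasoning

**31 ⇒ 29 + 30, and 29 ⇒ 28.** The two ester C–O bonds (O8–tigloyl, O13–acetyl) are cut first. Neither ester would survive the enolate, hydride or fluoride steps, and the primary O13 can be told from the secondary O8 by rate. The forward reactions must acylate without base strong enough to touch C6–H.

**28 ⇒ 27.** The C10–H bond and three O–Si bonds are cut. C1 is kept as its silyl enol ether until the end: the enol ether is the direct product of the ring-forming cycloreversion and keeps C1, C2 and C10 out of every enolate and hydride step. Ketonisation then has to set C10.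

**27 ⇒ 26 ⇒ 22 + 25.** The butenolide is cut at C7=C11 (ring-closing metathesis) and at O6–C12 (esterification). A condensation of a C7 enolate with an α-keto ester was considered for the same bonds. It leaves the geometry of the exocyclic alkene, and so the choice between lactonisation and no lactonisation, uncontrolled. Closing the alkene inside a five-membered ring fixes its position and geometry and brings C13 in already oxygenated.

**22 ⇒ 21 ⇒ 18.** The C6–H bond is cut (hydride to a ketone held in a chelate with the oxirane oxygen), then the C7 methylidene (Mannich–elimination at the only enolisable position of 18). With C7 sp2 the oxirane is the only stereocontrol element beside the carbonyl, and the anti epoxy alcohol it gives is the relation found in the target.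

**18 ⇒ 17 ⇒ 16 ⇒ 15.** The two oxirane C–O bonds are cut. A hydroxyl-directed epoxidation of a Z allylic alcohol gives the syn (threo) epoxy alcohol, the opposite of the target relation. The carbinol is therefore made as the C6 epimer (16, by catalyst-controlled reduction of 15), used to place the oxirane (17), and oxidised away (18). The concerted oxygen transfer keeps the Z geometry as the cis oxirane.

**15 ⇒ 13 ⇒ 7 + 12.** In 15 the bonds C1–C4 and C5–C10 are re-formed to give the tricyclic ketone 13, and in 13 the bonds C4–C5 and C1–C10 are cut. This is the key disconnection: the ring is made by strain release instead of an end-to-end closure. The four stereocentres of 13 are destroyed again, so only regiochemistry matters. The forward photocycloaddition needs the oxygen-bearing alkene carbon of 12 on the β-carbon of 7.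

**7 ⇒ 6 ⇒ 5 ⇒ 3 ⇒ 2 ⇒ 1.** The C10 methyl is cut (1,2-addition to 5, then oxidative 1,3-transposition of 6). Enone 5 comes from monoacetate 3 by oxidation and loss of acetate, and 3 from the meso diol 2 by enzymatic desymmetrisation. This buys the C8 stereocentre, the only one carried through the key step.

**12 ⇒ 11 ⇒ 9 ⇒ 8, and 25 ⇒ 24 ⇒ 23.** The cyclobutene is the thermodynamic silyl enol ether of 11, made by imine alkylation of 8. The acrylic acid 25 comes from 23 by silylation and saponification.

## Alternatives that were turned down

**Alternative 1:** The ten-membered ring is cut at C8–C9 and rebuilt from a six-membered 1,5-diene alkoxide. An anionic oxy-Cope rearrangement breaks C1–C6, forms C8–C9 and, after protonation of the C1/C10 enolate, gives the dienone A1.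
- For it: one sigmatropic step at low temperature makes the ring with the C1 ketone and the 4Z alkene in place. It needs no photochemistry and cannot leak into a Cope manifold. On the reliability of ring formation it is stronger than the chosen route.
- Against it: A1 has a C6=C7 alkene where the target needs a C6–O bond and a C7=C11 bond. The conjugated 4,6-diene would have to be oxygenated at C6 and carbon-substituted at C7 while C4=C5 is kept for the oxirane. C8 is created in the rearrangement and is not bought, and C10 still depends on an enolate protonation.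
- Comparison: the chosen route delivers C6 as a ketone (15, 18), the handle used for the oxirane relay, the C7 methylidene and the C6 hydride step. That outweighs the thermal risk of step 10.

**Alternative 2:** The C4–C5–C6 triad is made in an open-chain C1–C9 fragment. A Payne rearrangement, in which the C4 alkoxide opens a neighbouring 5,6-oxirane with inversion at C5, gives A2 with the cis-4,5-oxirane and a free C6 hydroxyl.
- For it: the three contiguous centres are set by reagent control in an acyclic chain and relayed stereospecifically, and the equilibrium favours the more substituted oxirane. On control of the triad it is stronger than the relay of steps 11–15, and the C7=C11 geometry is fixed early.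
- Against it: A2 is still acyclic. The ten-membered ring must be closed end to end with the oxirane present, and C9–C10, C10–C1 and the C10 centre remain to be made. A2 carries three kinds of protecting group on four oxygens.
- Comparison: the chosen route closes the ring independently of concentration, before any sensitive group exists, and uses one silyl group throughout.

**Alternative 3:** The ring and the butenolide are cut together at C6–C7, C11–C12 and C12–O6. A metal-mediated carbonylative [2+2+1] coupling of a C6 aldehyde with a tethered C7≡C11 alkyne (hetero-Pauson–Khand) would give A3.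
- For it: it is the most convergent plan. A3 is three routine operations (two deprotections with two acylations) from 31, and it is clearly shorter than the chosen route if the key step works.
- Against it: this coupling is established for tethers that close five- and six-membered rings. Forcing it to close a ten-membered ring asks the metallacycle to beat oligomerisation with no conformational help. The α,β-epoxy aldehyde is exposed to a low-valent metal, and C6 is formed with no control element.
- Comparison: the chosen route is longer, but its ring-forming steps have direct precedent for this ring size, and C6 is set by a chelate.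

Key step: step 9

## Remarks and assumptions

- Atom numbers C1–C15 in the discussion are the germacrane numbers of the target (C14 = methyl on C10, C15 = methyl on C4, C11–C13 = lactone carbons).
- Triol 1 is the commercial all-cis hydrogenation product of phloroglucinol and is used as purchased.
- Assumption: the lipase in step 2 is taken to acetylate the hydroxyl that gives 3 as drawn. If it prefers the enantiotopic hydroxyl, the same monoacetate is reached by lipase hydrolysis of the meso diacetate.
- The silyl group on the cyclobutene is tert-butyldimethylsilyl, not trimethylsilyl, so that the enol ether released in step 10 can serve as the protecting group of C1.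
- Descriptors that do not matter are left open or drawn as one isomer: C1 of 6, C2 of 10 and 11, C3 of 19 and 20, and the C1=C10 geometry of 14–27.

## Route

Step 1
Reactants: 1 cis,cis-cyclohexane-1,3,5-triol
Product: 2 cis,cis-5-[(tert-butyldimethylsilyl)oxy]cyclohexane-1,3-diol (meso)
Conditions: TBSCl (1.0 equiv), imidazole, DMF, 0 °C to rt
Reagents that add atoms: tert-butyldimethylsilyl chloride, C[Si](C)(Cl)C(C)(C)C
Why: Statistical mono-silylation of three equivalent secondary hydroxyls; the mono-ether is separated from bis-ether and recovered triol. No stereocentre is created, since 2 is meso.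

Step 2
Reactants: 2 cis,cis-5-[(tert-butyldimethylsilyl)oxy]cyclohexane-1,3-diol
Product: 3 (1R,3S,5S)-3-[(tert-butyldimethylsilyl)oxy]-5-hydroxycyclohexyl acetate
Conditions: Novozym 435 (immobilised Candida antarctica lipase B), vinyl acetate, i-Pr2O, 30 °C
Reagents that add atoms: vinyl acetate, C=COC(C)=O
Why: Lipase-catalysed transesterification distinguishes the two enantiotopic hydroxyls of the meso diol (enzymatic desymmetrisation), and vinyl acetate makes the acyl transfer irreversible. This fixes the absolute configuration of the silyloxy-bearing carbon, the future C8.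

Step 3
Reactants: 3 (1R,3S,5S)-3-[(tert-butyldimethylsilyl)oxy]-5-hydroxycyclohexyl acetate
Product: 5 (R)-5-[(tert-butyldimethylsilyl)oxy]cyclohex-2-en-1-one, via acetoxy ketone 4 (not isolated)
Conditions: (COCl)2, DMSO, CH2Cl2, −78 °C; Et3N, −78 °C to rt
Reagents that add atoms: none
Why: Swern oxidation gives the β-acetoxy ketone, which loses acetate by E1cB on warming with triethylamine; acetate leaves far more readily than the silanolate on the other β-carbon. The silyloxy stereocentre is not touched (its descriptor becomes R).

Step 4
Reactants: 5 (R)-5-[(tert-butyldimethylsilyl)oxy]cyclohex-2-en-1-one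
Product: 6 (5R)-5-[(tert-butyldimethylsilyl)oxy]-1-methylcyclohex-2-en-1-ol (both C1 epimers)
Conditions: MeLi, CeCl3, THF, −78 °C
Reagents that add atoms: methyllithium, [Li]C
Why: The organocerium reagent adds 1,2 to the enone and suppresses enolisation, which would expel the β-silyloxy group. The configuration of the new carbinol carbon is immaterial.

Step 5
Reactants: 6 (5R)-5-[(tert-butyldimethylsilyl)oxy]-1-methylcyclohex-2-en-1-ol
Product: 7 (S)-5-[(tert-butyldimethylsilyl)oxy]-3-methylcyclohex-2-en-1-one
Conditions: PCC, NaOAc, 4 Å MS, CH2Cl2, rt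
Reagents that add atoms: none
Why: Babler–Dauben oxidative transposition: the tertiary allylic chromate ester undergoes a [3,3] shift and oxidation, moving the carbonyl to the far allylic terminus and leaving the methyl on the β-carbon. The stereocentre is unchanged in space and is now S because the carbonyl lies on its other side.

Step 6
Reactants: 8 cyclobutanone
Product: 9 N-cyclobutylidenecyclohexanamine
Conditions: cyclohexylamine, 4 Å MS, Et2O, rt
Reagents that add atoms: cyclohexylamine, NC1CCCCC1
Why: Condensation of the strained, electrophilic ketone with a primary amine; the sieves remove water.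

Step 7
Reactants: 9 N-cyclobutylidenecyclohexanamine
Product: 11 2-methylcyclobutan-1-one (racemic), via N-(2-methylcyclobutylidene)cyclohexanamine 10 (not isolated)
Conditions: LDA, THF, −78 to 0 °C; MeI, −78 °C to rt; aq. oxalic acid, pentane, rt
Reagents that add atoms: iodomethane, CI; water, O
Why: Alkylation of the lithiated imine (metalloenamine) gives clean mono-C-methylation and avoids the self-aldol reaction of cyclobutanone enolates; mild acid hydrolysis returns the ketone. The stereocentre is racemic and is erased in step 8.

Step 8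
Reactants: 11 2-methylcyclobutan-1-one
Product: 12 tert-butyldimethyl[(2-methylcyclobut-1-en-1-yl)oxy]silane
Conditions: TBSCl, NaI, Et3N, MeCN, rt to 45 °C
Reagents that add atoms: tert-butyldimethylsilyl chloride, C[Si](C)(Cl)C(C)(C)C
Why: Silyl iodide formed in situ silylates under equilibrating conditions, which favour the more substituted enol ether; the minor 4-methyl isomer is removed by fractional distillation.

Step 9
Reactants: 7 (S)-5-[(tert-butyldimethylsilyl)oxy]-3-methylcyclohex-2-en-1-one; 12 tert-butyldimethyl[(2-methylcyclobut-1-en-1-yl)oxy]silane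
Product: 13 (9S)-2,9-bis[(tert-butyldimethylsilyl)oxy]-1,5-dimethyl-cis,anti,cis-tricyclo[4.4.0.0(2,5)]decan-7-one (mixture of diastereomers; one drawn, cyclobutane anti to the C9 oxygen)
Conditions: hν (Hg lamp, uranium-glass filter, λ > 340 nm), 12 (5 equiv), degassed CH2Cl2, −40 °C
Reagents that add atoms: none
Why: Excitation of the enone and intersystem crossing give the triplet enone, which adds the electron-rich cyclobutene stepwise: the nucleophilic methyl-bearing carbon C4 bonds to the electrophilic α-carbon C5, and the 1,4-diradical (tertiary radical at C10, α-silyloxy radical at C1) spin-inverts and closes C1–C10. The closest known reaction type is the enone–alkene [2+2] photocycloaddition of cyclohexenones with enol ethers and with donor- or acceptor-substituted cyclobutenes, the photochemical half of photo-thermal olefin metathesis. One ring is closed, the central cyclobutane C1–C4–C5–C10, by intermolecular [2+2], that is radical addition followed by recombination of the 1,4-diradical to a four-membered ring. Of the four new stereocentres, C1 and C4 are held cis by the ring of 12, C5 and C10 close to the less strained cis ring fusion, the anti placing of the outer rings follows from exo approach, and the relation to C8 is only weakly biased; a mixture is expected and tolerated because all four centres become sp2 in step 10. The one selectivity the step needs is head-to-tail regiochemistry, secured by the silyloxy donor, which polarises the alkene and stabilises the radical at C1; the methyl on C4 does not oppose it. Excess 12 and the long-wavelength filter suppress enone dimerisation and Norrish cleavage of the product ketone. C8 is remote from the chromophore and is not affected.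

Step 10
Reactants: 13 (9S)-2,9-bis[(tert-butyldimethylsilyl)oxy]-1,5-dimethyltricyclo[4.4.0.0(2,5)]decan-7-one
Product: 15 (2Z,6E,9S)-6,9-bis[(tert-butyldimethylsilyl)oxy]-3,7-dimethylcyclodeca-2,6-dien-1-one, via E-dienone 14 (not isolated)
Conditions: degassed PhMe, 2,6-di-tert-butylpyridine (cat.), sealed tube, 180 °C; then (PhS)2 (10 mol %), hν (sunlamp), PhH, rt
Reagents that add atoms: none
Why: Thermal homolysis of the bond shared by the two four-membered rings (C1–C4) gives a 1,4-diyl stabilised by the oxygen at C1, and β-scission of C5–C10 releases the strain of both cyclobutanes and forms the tetrasubstituted enol ether and the enone conjugated with C6=O (the thermal half of photo-thermal olefin metathesis). All four stereocentres made in step 9 become sp2, so every diastereomer of 13 converges; reversible addition of phenylthiyl radicals then funnels the C4=C5 mixture to the ring-cis (Z) enone, the stable geometry in a ten-membered ring. C8 is untouched.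

Step 11
Reactants: 15 (2Z,6E,9S)-6,9-bis[(tert-butyldimethylsilyl)oxy]-3,7-dimethylcyclodeca-2,6-dien-1-one
Product: 16 (1R,2Z,6E,9S)-6,9-bis[(tert-butyldimethylsilyl)oxy]-3,7-dimethylcyclodeca-2,6-dien-1-ol
Conditions: (S)-2-methyl-CBS-oxazaborolidine (0.3 equiv), catecholborane, PhMe, −78 °C
Reagents that add atoms: none
Why: Corey–Bakshi–Shibata reduction: the ketone binds the catalyst boron anti to its larger arm, the Z-alkenyl group, and hydride is delivered in the same sense as acetophenone to (R)-1-phenylethanol, giving the (R)-carbinol by catalyst control. Catecholborane at −78 °C reduces 1,2 and leaves the silyl enol ether alone. This centre is temporary: it is the C6 epimer of the target and serves only to place the oxirane.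

Step 12
Reactants: 16 (1R,2Z,6E,9S)-6,9-bis[(tert-butyldimethylsilyl)oxy]-3,7-dimethylcyclodeca-2,6-dien-1-ol
Product: 17 (1S,2R,4S,6E,10R)-4,7-bis[(tert-butyldimethylsilyl)oxy]-6,10-dimethyl-11-oxabicyclo[8.1.0]undec-6-en-2-ol (target numbering 4R,5S,6R,8S)
Conditions: VO(acac)2 (5 mol %), t-BuOOH (decane), PhH, 5 °C to rt
Reagents that add atoms: tert-butyl hydroperoxide, CC(C)(C)OO
Why: Hydroxyl-directed epoxidation through a vanadium(V) alkoxide–peroxide: A(1,3) strain between C3 and the C6 substituents keeps H6 in the alkene plane, so oxygen is delivered from the hydroxyl face and gives the threo epoxy alcohol. The transfer is concerted, so the Z geometry is kept as a cis-oxirane, which fixes C4 (R) and C5 (S). The bound allylic alkene reacts far faster than the hindered enol ether.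

Step 13
Reactants: 17 (1S,2R,4S,6E,10R)-4,7-bis[(tert-butyldimethylsilyl)oxy]-6,10-dimethyl-11-oxabicyclo[8.1.0]undec-6-en-2-ol
Product: 18 (1R,4S,6E,10R)-4,7-bis[(tert-butyldimethylsilyl)oxy]-6,10-dimethyl-11-oxabicyclo[8.1.0]undec-6-en-2-one
Conditions: Dess–Martin periodinane, NaHCO3, CH2Cl2, 0 °C to rt
Reagents that add atoms: none
Why: Buffered Dess–Martin oxidation converts the carbinol into the ketone without opening the oxirane or hydrolysing the enol ether. The temporary C6 centre is removed after it has done its work; the descriptor of C5 changes to R by priority only.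

Step 14
Reactants: 18 (1R,4S,6E,10R)-4,7-bis[(tert-butyldimethylsilyl)oxy]-6,10-dimethyl-11-oxabicyclo[8.1.0]undec-6-en-2-one
Product: 21 (1R,4S,6E,10R)-4,7-bis[(tert-butyldimethylsilyl)oxy]-6,10-dimethyl-3-methylidene-11-oxabicyclo[8.1.0]undec-6-en-2-one, via Mannich base 19 (not isolated), via ammonium iodide 20 (not isolated)
Conditions: LDA, THF, −78 °C; CH2=NMe2+ I−, −78 to 0 °C; MeI, Et2O, rt; aq. NaHCO3, CH2Cl2, rt
Reagents that add atoms: N,N-dimethylmethyleneiminium iodide (Eschenmoser's salt), C=[N+](C)C.[I-]
Why: C7 carries the only enolisable hydrogens; the kinetic lithium enolate at −78 °C keeps its β-silyloxy group and undergoes a Mannich reaction with Eschenmoser's salt. Quaternisation and E1cB loss of trimethylamine, a much better leaving group than silanolate, give the α-methylene ketone; C7 ends sp2, so no stereocentre is retained.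

Step 15
Reactants: 21 (1R,4S,6E,10R)-4,7-bis[(tert-butyldimethylsilyl)oxy]-6,10-dimethyl-3-methylidene-11-oxabicyclo[8.1.0]undec-6-en-2-one
Product: 22 (1S,2S,4S,6E,10R)-4,7-bis[(tert-butyldimethylsilyl)oxy]-6,10-dimethyl-3-methylidene-11-oxabicyclo[8.1.0]undec-6-en-2-ol (target numbering 4R,5S,6S,8S)
Conditions: Zn(BH4)2, Et2O, −40 to −10 °C
Reagents that add atoms: none
Why: Zinc chelates the carbonyl and oxirane oxygens and hydride attacks the chelate from the side away from the oxirane carbon C4, the established way to anti (erythro) epoxy alcohols; this sets C6 as S. Zinc borohydride reduces enones 1,2, and C7 is sp2, so no second α-stereocentre competes with the chelate.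

Step 16
Reactants: 23 ethyl 2-(hydroxymethyl)prop-2-enoate
Product: 24 ethyl 2-{[(tert-butyldimethylsilyl)oxy]methyl}prop-2-enoate
Conditions: TBSCl, imidazole, CH2Cl2, 0 °C to rt
Reagents that add atoms: tert-butyldimethylsilyl chloride, C[Si](C)(Cl)C(C)(C)C
Why: Standard silylation of a primary allylic alcohol.

Step 17
Reactants: 24 ethyl 2-{[(tert-butyldimethylsilyl)oxy]methyl}prop-2-enoate
Product: 25 2-{[(tert-butyldimethylsilyl)oxy]methyl}prop-2-enoic acid
Conditions: LiOH, THF/H2O, 0 °C to rt; then 1 M HCl to pH 3, 0 °C
Reagents that add atoms: lithium hydroxide, [Li+].[OH-]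
Why: Saponification of the ethyl ester; the primary silyl ether survives cold aqueous hydroxide and brief acidification.

Step 18
Reactants: 22 (1S,2S,4S,6E,10R)-4,7-bis[(tert-butyldimethylsilyl)oxy]-6,10-dimethyl-3-methylidene-11-oxabicyclo[8.1.0]undec-6-en-2-ol; 25 2-{[(tert-butyldimethylsilyl)oxy]methyl}prop-2-enoic acid
Product: 26 (1S,2S,4S,6E,10R)-4,7-bis[(tert-butyldimethylsilyl)oxy]-6,10-dimethyl-3-methylidene-11-oxabicyclo[8.1.0]undec-6-en-2-yl 2-{[(tert-butyldimethylsilyl)oxy]methyl}prop-2-enoate
Conditions: 25, 2,4,6-Cl3C6H2COCl, Et3N, THF, rt; then 22, DMAP, PhMe, rt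
Reagents that add atoms: none
Why: Yamaguchi esterification through the mixed anhydride and acylpyridinium acylates the hindered secondary allylic alcohol at oxygen, so C6 keeps its configuration. The amine bases are too weak to trigger Payne rearrangement of the epoxy alcohol.

Step 19
Reactants: 26 the acrylate ester of step 18
Product: 27 (1(10)E,4R,5S,6S,8S)-1,8,13-tris[(tert-butyldimethylsilyl)oxy]-4,5-epoxygermacra-1(10),7(11)-dien-12,6-olide
Conditions: Grubbs second-generation catalyst (15 mol %), degassed PhMe (0.005 M), 80 °C, Ar sparge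
Reagents that add atoms: none
Why: Ring-closing metathesis joins the C7 methylidene and the acrylate methylidene with loss of ethene and closes the five-membered lactone ring; the position and geometry of the tetrasubstituted C7=C11 alkene are fixed by the ring. The tetrasubstituted enol ether does not take part, and C6 and C8 are not touched.

Step 20
Reactants: 27 (1(10)E,4R,5S,6S,8S)-1,8,13-tris[(tert-butyldimethylsilyl)oxy]-4,5-epoxygermacra-1(10),7(11)-dien-12,6-olide
Product: 28 (4R,5S,6S,8S,10R)-4,5-epoxy-8,13-dihydroxy-1-oxogermacr-7(11)-en-12,6-olide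
Conditions: HF·pyridine, pyridine, THF, 0 °C to rt
Reagents that add atoms: none
Why: Fluoride cleaves the enol silyl ether first, and the enol ketonises by protonation at C10 from the face opposite the still silylated C8 oxygen, which flanks C10 across C9; this puts the methyl cis to O8 (10R). The two alkyl silyl ethers then fall; pyridine buffering spares the oxirane, and the absence of base protects C6 and C8.

Step 21
Reactants: 28 (4R,5S,6S,8S,10R)-4,5-epoxy-8,13-dihydroxy-1-oxogermacr-7(11)-en-12,6-olide
Product: 29 (4R,5S,6S,8S,10R)-13-acetoxy-4,5-epoxy-8-hydroxy-1-oxogermacr-7(11)-en-12,6-olide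
Conditions: Ac2O (1.1 equiv), 2,4,6-collidine, CH2Cl2, −20 °C
Reagents that add atoms: acetic anhydride, CC(=O)OC(C)=O
Why: The primary allylic hydroxyl is acetylated much faster than the hindered secondary C8 hydroxyl at low temperature. Collidine is too weak a base to deprotonate the butenolide.

Step 22
Reactants: 29 (4R,5S,6S,8S,10R)-13-acetoxy-4,5-epoxy-8-hydroxy-1-oxogermacr-7(11)-en-12,6-olide; 30 tiglic acid ((E)-2-methylbut-2-enoic acid)
Product: 31 (4R,5S,6S,8S,10R)-13-acetoxy-4,5-epoxy-1-oxo-8-[(E)-2-methylbut-2-enoyloxy]germacr-7(11)-en-12,6-olide (CNP0229937.1)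
Conditions: 30, 2,4,6-Cl3C6H2COCl, Et3N, PhMe, rt; then 29, DMAP, 0 °C to rt
Reagents that add atoms: none
Why: Yamaguchi esterification acylates O8 with retention at C8 and without isomerising the (E)-2-methylbut-2-enoyl group. The mild conditions leave C6, C10 and the oxirane untouched and give the target.

## Compound list

1 | cis,cis-cyclohexane-1,3,5-triol | O[C@H]1C[C@@H](O)C[C@@H](O)C1 | starting material
2 | cis,cis-5-[(tert-butyldimethylsilyl)oxy]cyclohexane-1,3-diol (meso) | O[C@H]1C[C@@H](O)C[C@@H](O[Si](C)(C)C(C)(C)C)C1 | intermediate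
3 | (1R,3S,5S)-3-[(tert-butyldimethylsilyl)oxy]-5-hydroxycyclohexyl acetate | O[C@H]1C[C@@H](OC(C)=O)C[C@@H](O[Si](C)(C)C(C)(C)C)C1 | intermediate
4 | (1S,3R)-3-[(tert-butyldimethylsilyl)oxy]-5-oxocyclohexyl acetate | O=C1C[C@@H](OC(C)=O)C[C@@H](O[Si](C)(C)C(C)(C)C)C1 | intermediate (not isolated)
5 | (R)-5-[(tert-butyldimethylsilyl)oxy]cyclohex-2-en-1-one | O=C1C=CC[C@@H](O[Si](C)(C)C(C)(C)C)C1 | intermediate
6 | (5R)-5-[(tert-butyldimethylsilyl)oxy]-1-methylcyclohex-2-en-1-ol (C1 epimers) | CC1(O)C=CC[C@@H](O[Si](C)(C)C(C)(C)C)C1 | intermediate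
7 | (S)-5-[(tert-butyldimethylsilyl)oxy]-3-methylcyclohex-2-en-1-one | CC1=CC(=O)C[C@@H](O[Si](C)(C)C(C)(C)C)C1 | intermediate
8 | cyclobutanone | O=C1CCC1 | starting material
9 | N-cyclobutylidenecyclohexanamine | C1CCC(CC1)N=C1CCC1 | intermediate
10 | N-(2-methylcyclobutylidene)cyclohexanamine (racemic) | CC1CCC1=NC1CCCCC1 | intermediate (not isolated)
11 | 2-methylcyclobutan-1-one (racemic) | CC1CCC1=O | intermediate
12 | tert-butyldimethyl[(2-methylcyclobut-1-en-1-yl)oxy]silane | CC1=C(O[Si](C)(C)C(C)(C)C)CC1 | intermediate
13 | (9S)-2,9-bis[(tert-butyldimethylsilyl)oxy]-1,5-dimethyl-cis,anti,cis-tricyclo[4.4.0.0(2,5)]decan-7-one (one diastereomer drawn) | O=C1C[C@@H](O[Si](C)(C)C(C)(C)C)C[C@@]2(C)[C@@H]1[C@]3(C)CC[C@]23O[Si](C)(C)C(C)(C)C | intermediate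
14 | (2E,6E,9S)-6,9-bis[(tert-butyldimethylsilyl)oxy]-3,7-dimethylcyclodeca-2,6-dien-1-one | C/C1=C(O[Si](C)(C)C(C)(C)C)/CC/C(C)=C/C(=O)C[C@@H](O[Si](C)(C)C(C)(C)C)C1 | intermediate (not isolated)
15 | (2Z,6E,9S)-6,9-bis[(tert-butyldimethylsilyl)oxy]-3,7-dimethylcyclodeca-2,6-dien-1-one | C/C1=C(O[Si](C)(C)C(C)(C)C)/CC/C(C)=C\C(=O)C[C@@H](O[Si](C)(C)C(C)(C)C)C1 | intermediate
16 | (1R,2Z,6E,9S)-6,9-bis[(tert-butyldimethylsilyl)oxy]-3,7-dimethylcyclodeca-2,6-dien-1-ol | C/C1=C(O[Si](C)(C)C(C)(C)C)/CC/C(C)=C\[C@H](O)C[C@@H](O[Si](C)(C)C(C)(C)C)C1 | intermediate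
17 | (1S,2R,4S,6E,10R)-4,7-bis[(tert-butyldimethylsilyl)oxy]-6,10-dimethyl-11-oxabicyclo[8.1.0]undec-6-en-2-ol | C/C1=C(O[Si](C)(C)C(C)(C)C)/CC[C@@]2(C)O[C@H]2[C@H](O)C[C@@H](O[Si](C)(C)C(C)(C)C)C1 | intermediate
18 | (1R,4S,6E,10R)-4,7-bis[(tert-butyldimethylsilyl)oxy]-6,10-dimethyl-11-oxabicyclo[8.1.0]undec-6-en-2-one | C/C1=C(O[Si](C)(C)C(C)(C)C)/CC[C@@]2(C)O[C@H]2C(=O)C[C@@H](O[Si](C)(C)C(C)(C)C)C1 | intermediate
19 | (1R,4S,6E,10R)-4,7-bis[(tert-butyldimethylsilyl)oxy]-3-[(dimethylamino)methyl]-6,10-dimethyl-11-oxabicyclo[8.1.0]undec-6-en-2-one (C3 epimers) | C/C1=C(O[Si](C)(C)C(C)(C)C)/CC[C@@]2(C)O[C@H]2C(=O)C(CN(C)C)[C@@H](O[Si](C)(C)C(C)(C)C)C1 | intermediate (not isolated)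
20 | trimethylammonium iodide of 19 | C/C1=C(O[Si](C)(C)C(C)(C)C)/CC[C@@]2(C)O[C@H]2C(=O)C(C[N+](C)(C)C)[C@@H](O[Si](C)(C)C(C)(C)C)C1.[I-] | intermediate (not isolated)
21 | (1R,4S,6E,10R)-4,7-bis[(tert-butyldimethylsilyl)oxy]-6,10-dimethyl-3-methylidene-11-oxabicyclo[8.1.0]undec-6-en-2-one | C/C1=C(O[Si](C)(C)C(C)(C)C)/CC[C@@]2(C)O[C@H]2C(=O)C(=C)[C@@H](O[Si](C)(C)C(C)(C)C)C1 | intermediate
22 | (1S,2S,4S,6E,10R)-4,7-bis[(tert-butyldimethylsilyl)oxy]-6,10-dimethyl-3-methylidene-11-oxabicyclo[8.1.0]undec-6-en-2-ol | C/C1=C(O[Si](C)(C)C(C)(C)C)/CC[C@@]2(C)O[C@H]2[C@@H](O)C(=C)[C@@H](O[Si](C)(C)C(C)(C)C)C1 | intermediate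
23 | ethyl 2-(hydroxymethyl)prop-2-enoate | C=C(CO)C(=O)OCC | starting material
24 | ethyl 2-{[(tert-butyldimethylsilyl)oxy]methyl}prop-2-enoate | C=C(CO[Si](C)(C)C(C)(C)C)C(=O)OCC | intermediate
25 | 2-{[(tert-butyldimethylsilyl)oxy]methyl}prop-2-enoic acid | C=C(CO[Si](C)(C)C(C)(C)C)C(=O)O | intermediate
26 | (1S,2S,4S,6E,10R)-4,7-bis[(tert-butyldimethylsilyl)oxy]-6,10-dimethyl-3-methylidene-11-oxabicyclo[8.1.0]undec-6-en-2-yl 2-{[(tert-butyldimethylsilyl)oxy]methyl}prop-2-enoate | C/C1=C(O[Si](C)(C)C(C)(C)C)/CC[C@@]2(C)O[C@H]2[C@@H](OC(=O)C(=C)CO[Si](C)(C)C(C)(C)C)C(=C)[C@@H](O[Si](C)(C)C(C)(C)C)C1 | intermediate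
27 | (1(10)E,4R,5S,6S,8S)-1,8,13-tris[(tert-butyldimethylsilyl)oxy]-4,5-epoxygermacra-1(10),7(11)-dien-12,6-olide | C/C1=C(O[Si](C)(C)C(C)(C)C)/CC[C@@]2(C)O[C@H]2[C@H]3OC(=O)C(CO[Si](C)(C)C(C)(C)C)=C3[C@@H](O[Si](C)(C)C(C)(C)C)C1 | intermediate
28 | (4R,5S,6S,8S,10R)-4,5-epoxy-8,13-dihydroxy-1-oxogermacr-7(11)-en-12,6-olide | C[C@H]1C(=O)CC[C@@]2(C)O[C@H]2[C@H]3OC(=O)C(CO)=C3[C@@H](O)C1 | intermediate
29 | (4R,5S,6S,8S,10R)-13-acetoxy-4,5-epoxy-8-hydroxy-1-oxogermacr-7(11)-en-12,6-olide | C[C@H]1C(=O)CC[C@@]2(C)O[C@H]2[C@H]3OC(=O)C(COC(C)=O)=C3[C@@H](O)C1 | intermediate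
30 | tiglic acid, (E)-2-methylbut-2-enoic acid | C/C=C(\C)C(=O)O | starting material
31 | (4R,5S,6S,8S,10R)-13-acetoxy-4,5-epoxy-1-oxo-8-[(E)-2-methylbut-2-enoyloxy]germacr-7(11)-en-12,6-olide (CNP0229937.1) | C/C=C(\C)C(=O)O[C@H]1C[C@@H](C)C(=O)CC[C@@]2(C)O[C@H]2[C@H]2OC(=O)C(COC(C)=O)=C12 | target

## Step count and least certain steps

Total: 22 steps. Longest linear sequence: 17 steps (steps 1–5, 9–15, 18–22).

**Step 9 (key step).** The new C1–C10 bond joins two fully substituted carbons beside a third (C4). Closure of the 1,4-diradical may therefore be slow, so that reversion to the partners, head-to-head addition and enone dimerisation gain ground. Fallback: a silicon tether makes the addition intramolecular and forces C1 onto C10. It sets out from 7 and 11 and comes back at 15. Compound 7 is desilylated (HF, MeCN, 0 °C) to (S)-5-hydroxy-3-methylcyclohex-2-en-1-one F1. Compound 11 is silylated under the conditions of step 8 with i-Pr2SiCl2 in place of the monochlorosilane to give chloro[(2-methylcyclobut-1-en-1-yl)oxy]di(propan-2-yl)silane F2. F2 is joined to F1 (imidazole, CH2Cl2) to give the mixed bis-silyl ether F3. Irradiation of F3 at high dilution under the conditions of step 9 should give the tethered photoadduct F4 through a seven-membered siloxane ring. HF·pyridine removes the tether to give the diol F5, and TBSOTf/2,6-lutidine gives the bis-silyl ether F6, the diastereomer of 13 with the cyclobutane on the face of the C8 oxygen. F6 is thermolysed as in step 10 and rejoins the route at 15.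

**Step 10.** At the temperature needed for cycloreversion the 1,5-diene may undergo Cope rearrangement to the divinylcyclohexanone (also reachable by the other scission of the diyl), and silanol may be lost from C8, which is β to the C6 ketone. Fallback: an oxy-anion-accelerated cycloreversion far below the Cope threshold. It sets out from 11 and 7 and comes back at 15. Compound 11 is silylated with TMSCl/NaI/Et3N to trimethyl[(2-methylcyclobut-1-en-1-yl)oxy]silane F7, which is added to 7 as in step 9 to give the trimethylsilyl-protected photoadduct F8. K2CO3/MeOH at 0 °C frees the tertiary cyclobutanol F9 while the secondary silyl ether stays. KHMDS/18-crown-6 in THF (−78 to 0 °C) gives the alkoxide, in which the oxy-anion weakens C1–C4, so the same two bonds break to give the potassium enolate F10 of the ten-membered dienone. Trapping with TBSCl and the disulfide equilibration of step 10 give 15.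

**Step 11.** Facial discrimination may be insufficient, because the small group is a β-branched ring methylene and the presentation of the Z-alkenyl group to the catalyst depends on ring conformation. Fallback: stoichiometric inversion instead of catalyst control. It sets out from 15 and comes back at 16. Luche reduction (NaBH4, CeCl3, MeOH, −78 °C) gives 16 together with its C1 epimer, the (1S)-alcohol F11, and the two are separated. F11 is inverted by Mitsunobu esterification (4-nitrobenzoic acid, PPh3, DIAD) to the 4-nitrobenzoate F12 of 16, which K2CO3/MeOH converts into 16.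

**Step 19.** Ring closure may fail: both alkenes are 1,1-disubstituted, one is electron-poor and the other is flanked by two oxygenated carbons, so the catalyst may decompose before turnover. Fallback: build the butenolide by aldol condensation. It sets out from 18 and comes back at 27. The lithium enolate of 18 (LDA, −78 °C) is added to ethyl 3-[(tert-butyldimethylsilyl)oxy]-2-oxopropanoate F13 (a separately made reagent) to give the tertiary aldol F14. Burgess reagent removes water through the ketone enolate to give the alkylidene keto ester F15 as a mixture of geometric isomers. Zn(BH4)2 reduces C6 under the chelate control of step 15. The isomer with the ester cis to C6 lactonises directly to 27; the other remains as the hydroxy ester F16, which is photoisomerised (254 nm) and then lactonises to 27 as well.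

**Step 20.** Ketonisation may show poor or reversed facial selectivity, for instance if a hydroxyl freed early delivers the proton intramolecularly or the ring exposes the other face. Acid may also open the oxirane, including transannular attack by the enol. Fallback: reagent-controlled protonation separated from the removal of the alkyl silyl ethers. It sets out from 27 and comes back at 28. Compound 27 is treated with benzoyl fluoride and ethanol in the presence of a cinchona alkaloid (quinine or quinidine series, chosen by screening; DMF, rt). This latent source of hydrogen fluoride cleaves only the enol silyl ether and protonates C10 within the chiral ammonium enolate ion pair, giving the bis-silyl ketone F17. HF·pyridine/pyridine then removes the two alkyl silyl ethers to give 28.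

## Further compounds

F1 | step 9 | (S)-5-hydroxy-3-methylcyclohex-2-en-1-one | CC1=CC(=O)C[C@@H](O)C1
F2 | step 9 | chloro[(2-methylcyclobut-1-en-1-yl)oxy]di(propan-2-yl)silane | CC1=C(O[Si](Cl)(C(C)C)C(C)C)CC1
F3 | step 9 | (S)-3-methyl-5-({[(2-methylcyclobut-1-en-1-yl)oxy]di(propan-2-yl)silyl}oxy)cyclohex-2-en-1-one | CC1=CC(=O)C[C@@H](O[Si](C(C)C)(C(C)C)OC2=C(C)CC2)C1
F4 | step 9 | silicon-tethered cis,anti,cis photoadduct (O2 and O9 bridged by di(propan-2-yl)silylene) | O=C1C[C@@H]2C[C@]3(C)[C@H]1[C@@]4(C)CC[C@@]34O[Si](C(C)C)(C(C)C)O2
F5 | step 9 | (9S)-2,9-dihydroxy-1,5-dimethyl-cis,anti,cis-tricyclo[4.4.0.0(2,5)]decan-7-one (cyclobutane syn to the C9 oxygen) | O=C1C[C@@H](O)C[C@]2(C)[C@H]1[C@@]3(C)CC[C@@]23O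
F6 | step 9 | diastereomer of 13 with the cyclobutane syn to the C9 oxygen | O=C1C[C@@H](O[Si](C)(C)C(C)(C)C)C[C@]2(C)[C@H]1[C@@]3(C)CC[C@@]23O[Si](C)(C)C(C)(C)C
F7 | step 10 | trimethyl[(2-methylcyclobut-1-en-1-yl)oxy]silane | CC1=C(O[Si](C)(C)C)CC1
F8 | step 10 | (9S)-9-[(tert-butyldimethylsilyl)oxy]-1,5-dimethyl-2-[(trimethylsilyl)oxy]-cis,anti,cis-tricyclo[4.4.0.0(2,5)]decan-7-one (one diastereomer drawn) | O=C1C[C@@H](O[Si](C)(C)C(C)(C)C)C[C@@]2(C)[C@@H]1[C@]3(C)CC[C@]23O[Si](C)(C)C
F9 | step 10 | (9S)-9-[(tert-butyldimethylsilyl)oxy]-2-hydroxy-1,5-dimethyl-cis,anti,cis-tricyclo[4.4.0.0(2,5)]decan-7-one | O=C1C[C@@H](O[Si](C)(C)C(C)(C)C)C[C@@]2(C)[C@@H]1[C@]3(C)CC[C@]23O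
F10 | step 10 | potassium (1E,5Z,8S)-8-[(tert-butyldimethylsilyl)oxy]-2,6-dimethyl-4-oxocyclodeca-1,5-dien-1-olate | C/C1=C([O-])/CC/C(C)=C\C(=O)C[C@@H](O[Si](C)(C)C(C)(C)C)C1.[K+]
F11 | step 11 | (1S,2Z,6E,9S)-6,9-bis[(tert-butyldimethylsilyl)oxy]-3,7-dimethylcyclodeca-2,6-dien-1-ol | C/C1=C(O[Si](C)(C)C(C)(C)C)/CC/C(C)=C\[C@@H](O)C[C@@H](O[Si](C)(C)C(C)(C)C)C1
F12 | step 11 | (1R,2Z,6E,9S)-6,9-bis[(tert-butyldimethylsilyl)oxy]-3,7-dimethylcyclodeca-2,6-dien-1-yl 4-nitrobenzoate | C/C1=C(O[Si](C)(C)C(C)(C)C)/CC/C(C)=C\[C@H](OC(=O)c2ccc(cc2)[N+](=O)[O-])C[C@@H](O[Si](C)(C)C(C)(C)C)C1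
F13 | step 19 | ethyl 3-[(tert-butyldimethylsilyl)oxy]-2-oxopropanoate | CCOC(=O)C(=O)CO[Si](C)(C)C(C)(C)C
F14 | step 19 | aldol adduct of 18 at C3 with F13 (tertiary alcohol, mixture of diastereomers) | C/C1=C(O[Si](C)(C)C(C)(C)C)/CC[C@@]2(C)O[C@H]2C(=O)C(C(O)(CO[Si](C)(C)C(C)(C)C)C(=O)OCC)[C@@H](O[Si](C)(C)C(C)(C)C)C1
F15 | step 19 | alkylidene keto ester from F14 (mixture of geometric isomers) | C/C1=C(O[Si](C)(C)C(C)(C)C)/CC[C@@]2(C)O[C@H]2C(=O)C(=C(CO[Si](C)(C)C(C)(C)C)C(=O)OCC)[C@@H](O[Si](C)(C)C(C)(C)C)C1
F16 | step 19 | hydroxy ester with the ester group trans to the C6 carbinol | C/C1=C(O[Si](C)(C)C(C)(C)C)/CC[C@@]2(C)O[C@H]2[C@@H](O)/C(=C(\CO[Si](C)(C)C(C)(C)C)C(=O)OCC)[C@@H](O[Si](C)(C)C(C)(C)C)C1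
F17 | step 20 | (4R,5S,6S,8S,10R)-8,13-bis[(tert-butyldimethylsilyl)oxy]-4,5-epoxy-1-oxogermacr-7(11)-en-12,6-olide | C[C@H]1C(=O)CC[C@@]2(C)O[C@H]2[C@H]3OC(=O)C(CO[Si](C)(C)C(C)(C)C)=C3[C@@H](O[Si](C)(C)C(C)(C)C)C1
A1 | alternative 1 | (4Z,6E)-4,10-dimethyl-8-(4-methoxybenzyloxy)cyclodeca-4,6-dien-1-one | C1[C@H](OCc2ccc(OC)cc2)/C=C/C=C(/C)CCC(=O)[C@@H]1C
A2 | alternative 2 | open-chain C1–C9 fragment with cis-4,5-oxirane and free C6 hydroxyl (8-O-triethylsilyl, 13-O-4-methoxybenzyl, 1-O- and 12-O-tert-butyldimethylsilyl) | C=C[C@H](O[Si](CC)(CC)CC)/C(=C(/COCc1ccc(OC)cc1)CO[Si](C)(C)C(C)(C)C)[C@H](O)[C@@H]2O[C@]2(C)CCCO[Si](C)(C)C(C)(C)C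
A3 | alternative 3 | (4R,5S,6S,8S,10R)-8-[(tert-butyldimethylsilyl)oxy]-4,5-epoxy-13-(4-methoxybenzyloxy)-1-oxogermacr-7(11)-en-12,6-olide | CC(C)(C)[Si](C)(C)O[C@H]1C[C@@H](C)C(=O)CC[C@@]2(C)O[C@H]2[C@H]2OC(=O)C(COCc3ccc(OC)cc3)=C12
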